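**Retrosynthetic overview**
1. Endgame: C6–Cl by SN2 on the (6R)-allylic alcohol; the ten-membered ring is closed last, at C2–C3, by an intramolecular Nozaki–Hiyama–Kishi reaction of a (Z)-iododiene with the neopentyl C2 aldehyde.
2. Lactone ring: a 4-bromobutenolide (C3–C8, C16–C19, from a vinylogous Mukaiyama aldol) is joined to the ring A aldehyde at C8–C9; directed epoxidation, oxidation/chelation-controlled reduction and SmI2 opening then give 8-OH, 9-OAc and H-17.
3. Ring A first: a five-membered carbonyl ylide (C13=O+–C10−) adds across allene in a (3+2) cycloaddition that forms C12–C13 and C10–C11; SmI2 then cuts the temporary C10–O bridge, which leaves the 13-hydroxyl.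
4. Enabling feature: in ring A the C13 oxygen is 1,4 to C10 (through C14–C1); C10 carries the oxygenated C9 (a carbonyl that stabilises a diazo/carbenoid carbon), sits next to quaternary C1 (no β-hydrogen) and next to C11 with its exocyclic methylene C20 (the central carbon of allene).
5. C1 comes from Johnson–Claisen chirality transfer; ring order: ring A (with oxygen bridge) → γ-lactone → ten-membered ring.

Key step: step 8

Remark: locants C1–C20 are the usual briarane locants of the target (C1 quaternary, methyl C15; C11 bears methylene C20; lactone C7–O–C19); compounds 1, 13, 18, 19 and 22 are taken as purchasable.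

**Route**

Step 1
Reactants: 1 tert-butyl(but-3-yn-1-yloxy)diphenylsilane
Product: 3 (E)-6-[(tert-butyldiphenylsilyl)oxy]-4-methylhex-3-en-2-one, via alkenylalane 2 (not isolated)
Conditions: Me3Al, Cp2ZrCl2 (cat.), CH2Cl2, 0 °C to rt; then AcCl, Pd(PPh3)4 (cat.), THF, 0 °C
Reagents that add atoms: trimethylaluminium C[Al](C)C; acetyl chloride CC(Cl)=O
Why: Zirconium-catalysed Negishi carboalumination adds methyl and aluminium syn across the terminal alkyne (methyl to the internal carbon), and palladium-catalysed acylation of the alkenylalane with retention should give the (E)-enone.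

Step 2
Reactants: 3 (E)-6-[(tert-butyldiphenylsilyl)oxy]-4-methylhex-3-en-2-one
Product: 4 (S,E)-6-[(tert-butyldiphenylsilyl)oxy]-4-methylhex-3-en-2-ol
Conditions: (R)-1-methyl-3,3-diphenyltetrahydro-1H,3H-pyrrolo[1,2-c][1,3,2]oxazaborole (cat.), BH3·SMe2, THF, −20 °C
Reagents that add atoms: none
Why: Corey–Bakshi–Shibata 1,2-reduction, in which the (R)-oxazaborolidine with the alkenyl group as the large substituent should deliver the (S)-carbinol.

Step 3
Reactants: 4 (S,E)-6-[(tert-butyldiphenylsilyl)oxy]-4-methylhex-3-en-2-ol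
Product: 6 methyl (S,E)-3-{2-[(tert-butyldiphenylsilyl)oxy]ethyl}-3-methylhex-4-enoate, via ketene acetal 5 (not isolated)
Conditions: MeC(OMe)3, EtCO2H (cat.), xylene, 140 °C, MeOH distilled off
Reagents that add atoms: trimethyl orthoacetate CC(OC)(OC)OC
Why: Johnson–Claisen rearrangement through a chair transition state with the carbinol methyl equatorial should transfer the (S)-carbinol chirality to quaternary C1 (methyl axial, silyloxyethyl equatorial) and give the (E)-propenyl group.

Step 4
Reactants: 6 methyl (S,E)-3-{2-[(tert-butyldiphenylsilyl)oxy]ethyl}-3-methylhex-4-enoate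
Product: 8 methyl (S)-5-[(tert-butyldiphenylsilyl)oxy]-3-(dimethoxymethyl)-3-methylpentanoate, via aldehyde 7 (not isolated)
Conditions: O3, CH2Cl2/MeOH, −78 °C; Me2S; then HC(OMe)3, PPTS, MeOH, rt
Reagents that add atoms: trimethyl orthoformate COC(OC)OC (both methoxy groups; the oxygen that ozone puts on aldehyde 7 leaves again as methyl formate)
Why: Ozonolysis cleaves the only alkene to the C2 aldehyde, and acid-catalysed acetalisation in the same flask masks it as the branched dimethyl acetal; C1 is not touched.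

Step 5
Reactants: 8 methyl (S)-5-[(tert-butyldiphenylsilyl)oxy]-3-(dimethoxymethyl)-3-methylpentanoate
Product: 10 methyl (S)-5-[(tert-butyldiphenylsilyl)oxy]-2-diazo-3-(dimethoxymethyl)-3-methylpentanoate, via trifluoroacetyl ester 9 (not isolated)
Conditions: LiN(i-Pr)2, THF, −78 °C; CF3CO2CH2CF3; then MsN3, Et3N, H2O, MeCN, rt
Reagents that add atoms: methanesulfonyl azide CS(=O)(=O)N=[N+]=[N-] (the trifluoroacetyl group of 9 is lost again)
Why: Deacylating (Regitz-type) diazo transfer: Claisen trifluoroacetylation activates C10, the only enolisable position, and the sulfonyl azide then delivers N2 with loss of the trifluoroacetyl group.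

Step 6
Reactants: 10 methyl (S)-5-[(tert-butyldiphenylsilyl)oxy]-2-diazo-3-(dimethoxymethyl)-3-methylpentanoate
Product: 11 methyl (S)-2-diazo-3-(dimethoxymethyl)-5-hydroxy-3-methylpentanoate
Conditions: Bu4NF, AcOH, THF, 0 °C
Reagents that add atoms: none
Why: Buffered fluoride desilylation; the diazo-conjugated ester is a poor acyl donor, so lactonisation of the hydroxy ester should be slow and 11 is oxidised at once.

Step 7
Reactants: 11 methyl (S)-2-diazo-3-(dimethoxymethyl)-5-hydroxy-3-methylpentanoate
Product: 12 methyl (S)-2-diazo-3-(dimethoxymethyl)-3-methyl-5-oxopentanoate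
Conditions: Dess–Martin periodinane, NaHCO3, CH2Cl2, 0 °C
Reagents that add atoms: none
Why: Dess–Martin oxidation is neutral and tolerates the diazo ester and the acetal, giving the C13 aldehyde.

Step 8
Reactants: 12 methyl (S)-2-diazo-3-(dimethoxymethyl)-3-methyl-5-oxopentanoate; 13 propadiene (allene)
Product: 15 methyl (1R,2S,4S)-2-(dimethoxymethyl)-2-methyl-6-methylidene-7-oxabicyclo[2.2.1]heptane-1-carboxylate, via carbonyl ylide 14 (not isolated)
Conditions: Rh2(OAc)4 (2 mol%), propadiene (20 equiv), CH2Cl2, sealed tube, 0 °C to rt, slow addition of 12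
Reagents that add atoms: none
Why: Proposed new method: Rh2(OAc)4 turns the diazo ester into a rhodium carbenoid at C10, which the C13 aldehyde oxygen traps (closure of the five-membered oxonium ring by O-attack on the carbenoid carbon) to give ylide 14; its (3+2) cycloaddition across one C=C bond of allene forms C10–C11 and C12–C13 suprafacially and closes ring A as the six-membered carbocycle of a 7-oxabicyclo[2.2.1]heptane, the oxygen bridge being a temporary ring. The closest known reaction type is the rhodium-catalysed tandem carbonyl ylide formation/intermolecular (3+2) cycloaddition of diazo carbonyl compounds with alkenes and alkynes, and allene is an established 2π partner of diazoalkanes and nitrones. Regiochemistry should follow polarity: the ester-stabilised, nucleophilic ylide carbon C10 bonds to the central sp carbon of allene, as the nucleophilic terminus of other 1,3-dipoles does, and the oxocarbenium-like C13 bonds to a CH2 terminus, which puts the exocyclic methylene C20 on C11. C10 and C13 are locked cis by the oxygen bridge, and their configuration relative to C1 is set by approach of allene to the ylide face anti to the branched dimethoxymethyl group (syn to methyl), so that C2 ends exo on the side of the bridge, as the cis relation of the 13-oxygen and C2 in the target requires. The step needs ylide formation to outrun other carbenoid pathways, which the quaternary C1 (no 1,2-hydride shift) and the fast five-membered closure should secure, and it needs capture of the ylide before proton shift or dimerisation, for which a large excess of allene and slow addition of 12 are used.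

Step 9
Reactants: 15 methyl (1R,2S,4S)-2-(dimethoxymethyl)-2-methyl-6-methylidene-7-oxabicyclo[2.2.1]heptane-1-carboxylate
Product: 16 methyl (1S,2S,4S)-2-(dimethoxymethyl)-4-hydroxy-2-methyl-6-methylidenecyclohexane-1-carboxylate
Conditions: SmI2, HMPA, t-BuOH, THF, −78 °C
Reagents that add atoms: none
Why: Ketyl-type reductive cleavage of the α-alkoxy ester by SmI2 breaks the strained C10–O bond and keeps the oxygen on C13; C10 should be protonated with retention because the freed C13 oxygen sits across the boat on the face it left and relays the proton there, while kinetic α-protonation of the dienolate keeps the methylene exocyclic.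

Step 10
Reactants: 16 methyl (1S,2S,4S)-2-(dimethoxymethyl)-4-hydroxy-2-methyl-6-methylidenecyclohexane-1-carboxylate
Product: 17 (1S,2S,4S)-2-(dimethoxymethyl)-4-hydroxy-2-methyl-6-methylidenecyclohexane-1-carbaldehyde
Conditions: i-Bu2AlH, CH2Cl2, −78 °C; aq. KNaC4H4O6
Reagents that add atoms: none
Why: Partial reduction of the hindered ester stops at the aluminium hemiacetal at low temperature and gives the C9 aldehyde on work-up without base, so C10 should not epimerise.

Step 11
Reactants: 18 2-bromoprop-2-en-1-ol; 19 ethynyltrimethylsilane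
Product: 20 2-methylidene-4-(trimethylsilyl)but-3-yn-1-ol
Conditions: PdCl2(PPh3)2 (cat.), CuI (cat.), Et3N, THF, rt
Reagents that add atoms: none
Why: Sonogashira coupling of the 1,1-disubstituted vinyl bromide assembles C3–C6 and C16.

Step 12
Reactants: 20 2-methylidene-4-(trimethylsilyl)but-3-yn-1-ol
Product: 21 2-methylidene-4-(trimethylsilyl)but-3-ynal
Conditions: Dess–Martin periodinane, NaHCO3, CH2Cl2, 0 °C
Reagents that add atoms: none
Why: Mild oxidation of the allylic alcohol gives the C6 enal, which is used without storage.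

Step 13
Reactants: 22 4-hydroxy-3-methylfuran-2(5H)-one (3-methyltetronic acid)
Product: 23 4-bromo-3-methylfuran-2(5H)-one
Conditions: (COBr)2, DMF (cat.), CH2Cl2, 0 °C to rt
Reagents that add atoms: oxalyl bromide O=C(Br)C(=O)Br
Why: Vilsmeier-type conversion of the vinylogous acid into the vinylogous acid bromide installs the C8 coupling handle.

Step 14
Reactants: 23 4-bromo-3-methylfuran-2(5H)-one
Product: 24 [(4-bromo-3-methylfuran-2-yl)oxy](tert-butyl)dimethylsilane
Conditions: TBSOTf, Et3N, CH2Cl2, 0 °C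
Reagents that add atoms: tert-butyldimethylsilyl trifluoromethanesulfonate CC(C)(C)[Si](C)(C)OS(=O)(=O)C(F)(F)F
Why: Soft enolisation and O-silylation give the 2-silyloxyfuran, the dienolate equivalent that is nucleophilic at C7.

Step 15
Reactants: 21 2-methylidene-4-(trimethylsilyl)but-3-ynal; 24 [(4-bromo-3-methylfuran-2-yl)oxy](tert-butyl)dimethylsilane
Product: 25 (R)-4-bromo-5-[(R)-1-hydroxy-2-methylidene-4-(trimethylsilyl)but-3-yn-1-yl]-3-methylfuran-2(5H)-one
Conditions: SiCl4, (S,S)-bisphosphoramide from N,N′-dimethyl-1,1′-binaphthyl-2,2′-diamine (5 mol%), i-Pr2NEt, CH2Cl2, −78 °C; aq. NaHCO3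
Reagents that add atoms: none
Why: Catalytic enantioselective vinylogous Mukaiyama aldol addition at the γ-carbon through an open transition state; the Lewis-base-bound silicon cation should select the aldehyde face and so set C7 and the (5R,1′R) carbinol C6, which is the C6 epimer needed for later inversion.

Step 16
Reactants: 25 (R)-4-bromo-5-[(R)-1-hydroxy-2-methylidene-4-(trimethylsilyl)but-3-yn-1-yl]-3-methylfuran-2(5H)-one
Product: 26 (R)-4-bromo-5-[(R)-1-(tert-butyldimethylsilyloxy)-2-methylidene-4-(trimethylsilyl)but-3-yn-1-yl]-3-methylfuran-2(5H)-one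
Conditions: TBSOTf, 2,6-lutidine, CH2Cl2, −78 °C
Reagents that add atoms: tert-butyldimethylsilyl trifluoromethanesulfonate CC(C)(C)[Si](C)(C)OS(=O)(=O)C(F)(F)F
Why: Silylation with a weak base protects the C6 hydroxyl without enolising the butenolide at C7.

Step 17
Reactants: 17 (1S,2S,4S)-2-(dimethoxymethyl)-4-hydroxy-2-methyl-6-methylidenecyclohexane-1-carbaldehyde; 26 (R)-4-bromo-5-[(R)-1-(tert-butyldimethylsilyloxy)-2-methylidene-4-(trimethylsilyl)but-3-yn-1-yl]-3-methylfuran-2(5H)-one
Product: 27 (9R)-carbinol from C8–C9 coupling (seco-briarane butenolide)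
Conditions: CrCl2, NiCl2 (cat.), DMSO/THF, rt
Reagents that add atoms: none
Why: Nozaki–Hiyama–Kishi coupling of the β-bromo enoate with the hindered aldehyde tolerates the free hydroxyl, lactone and alkyne, and Felkin–Anh attack anti to quaternary C1 should give the (9R)-alcohol that the next step needs.

Step 18
Reactants: 27 (9R)-carbinol from C8–C9 coupling (seco-briarane butenolide)
Product: 28 8,17-epoxy lactone (9R)-carbinol
Conditions: t-BuOOH, n-BuLi, THF, −78 to −20 °C
Reagents that add atoms: tert-butyl hydroperoxide CC(C)(C)OO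
Why: Hydroxyl-directed nucleophilic (Weitz–Scheffer-type) epoxidation: the lithium alkoxide of the (9R)-carbinol, in the conformer with C9–H eclipsing C8=C17, delivers the peroxide to C8 on the face anti to the C6 side chain, so the future 8-oxygen ends cis to H-7, and only the electron-poor alkene reacts.

Step 19
Reactants: 28 8,17-epoxy lactone (9R)-carbinol
Product: 29 13-acetate of the epoxy lactone (9R)-carbinol
Conditions: Ac2O (1.1 equiv), pyridine, CH2Cl2, 0 °C
Reagents that add atoms: acetic anhydride CC(=O)OC(C)=O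
Why: Selective acylation of the unhindered equatorial 13-hydroxyl; the 9-hydroxyl between C10 and the quaternary epoxide carbon should react much more slowly.

Step 20
Reactants: 29 13-acetate of the epoxy lactone (9R)-carbinol
Product: 30 9-keto 8,17-epoxy lactone
Conditions: Dess–Martin periodinane, NaHCO3, CH2Cl2, 0 °C
Reagents that add atoms: none
Why: Buffered Dess–Martin oxidation of the only free secondary alcohol gives the α,β-epoxy ketone without enolising C10.

Step 21
Reactants: 30 9-keto 8,17-epoxy lactone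
Product: 31 (9S)-carbinol of the 8,17-epoxy lactone
Conditions: Zn(BH4)2, Et2O, −20 °C
Reagents that add atoms: none
Why: Chelation-controlled reduction of the α,β-epoxy ketone (zinc bridges the carbonyl and epoxide oxygens, hydride enters anti to the epoxide carbon C17), reinforced by Felkin–Anh control from C10, should give the erythro epoxy alcohol, that is the (9S)-carbinol, a net inversion at C9.

Step 22
Reactants: 31 (9S)-carbinol of the 8,17-epoxy lactone
Product: 32 9,13-diacetate of the 8,17-epoxy lactone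
Conditions: Ac2O, pyridine, DMAP (cat.), CH2Cl2, rt
Reagents that add atoms: acetic anhydride CC(=O)OC(C)=O
Why: DMAP-catalysed acetylation of the hindered secondary 9-hydroxyl installs the second acetate of the target.

Step 23
Reactants: 32 9,13-diacetate of the 8,17-epoxy lactone
Product: 34 8-hydroxy lactone (17R), via 17-epimer 33 (not isolated)
Conditions: SmI2, Me2NCH2CH2OH, THF, −78 °C; then DBU (cat.), toluene, rt
Reagents that add atoms: none
Why: SmI2 opens the α,β-epoxy lactone at the C17–O bond α to the carbonyl and leaves the tertiary 8-hydroxyl; the samarium enolate is expected to be protonated anti to the C9 side chain, and DBU then equilibrates C17 to the more stable epimer with the methyl trans to that side chain and cis to 8-OH.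

Step 24
Reactants: 34 8-hydroxy lactone (17R)
Product: 35 1-iodoalkyne
Conditions: NIS, AgNO3 (cat.), DMF, rt, dark
Reagents that add atoms: N-iodosuccinimide O=C1CCC(=O)N1I
Why: Silver-catalysed iododesilylation of the alkynylsilane (a terminal alkyne formed by adventitious desilylation earlier would be iodinated as well) gives the iodoalkyne without touching the alkenes.

Step 25
Reactants: 35 1-iodoalkyne
Product: 36 (Z)-iododiene
Conditions: 2-nitrobenzenesulfonylhydrazide, Et3N, THF/i-PrOH, rt
Reagents that add atoms: none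
Why: Diimide made from the sulfonyl hydrazide adds hydrogen syn to the iodoalkyne faster than to the 1,1-disubstituted alkenes, which should give the (Z)-vinyl iodide of the C3=C4 bond.

Step 26
Reactants: 36 (Z)-iododiene
Product: 37 C2 aldehyde
Conditions: PPTS, acetone/H2O, 45 °C
Reagents that add atoms: water O
Why: Mild acid hydrolysis of the dimethyl acetal frees the non-enolisable neopentyl aldehyde; the secondary silyl ether, acetates and vinyl iodide tolerate PPTS.

Step 27
Reactants: 37 C2 aldehyde
Product: 38 ten-membered (2S)-allylic alcohol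
Conditions: CrCl2, NiCl2 (cat.), DMSO/THF, high dilution, rt
Reagents that add atoms: none
Why: Intramolecular Nozaki–Hiyama–Kishi reaction: the alkenylchromium formed with retention of the Z geometry adds to the C2 aldehyde and closes the ten-membered ring, and addition on the aldehyde face exposed in the cyclisation conformer is expected to give the (2S)-carbinol with its oxygen syn to the C1 methyl.

Step 28
Reactants: 38 ten-membered (2S)-allylic alcohol
Product: 39 2,9,13-triacetate 6-silyl ether
Conditions: Ac2O, pyridine, DMAP (cat.), CH2Cl2, rt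
Reagents that add atoms: acetic anhydride CC(=O)OC(C)=O
Why: Acetylation of the secondary 2-hydroxyl; the tertiary 8-hydroxyl should not be acylated under these conditions.

Step 29
Reactants: 39 2,9,13-triacetate 6-silyl ether
Product: 40 (6R)-allylic alcohol triacetate
Conditions: HF·pyridine, pyridine, THF, 0 °C to rt
Reagents that add atoms: none
Why: Buffered HF cleaves the secondary silyl ether without acyl migration or loss of the acetates.

Step 30
Reactants: 40 (6R)-allylic alcohol triacetate
Product: 41 CNP0268873.2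
Conditions: PPh3, (Cl3C)2CO, CH2Cl2, −20 to 0 °C
Reagents that add atoms: hexachloroacetone O=C(C(Cl)(Cl)Cl)C(Cl)(Cl)Cl
Why: Appel-type chlorination: chloride displaces the oxyphosphonium by SN2 with inversion to give the (6S)-chloride, the C7 oxygen disfavours ionisation and allylic transposition, and the tertiary 8-hydroxyl does not react.

**Compound list**
1 | tert-butyl(but-3-yn-1-yloxy)diphenylsilane | C#CCCO[Si](c1ccccc1)(c1ccccc1)C(C)(C)C | starting material
2 | (E)-{4-[(tert-butyldiphenylsilyl)oxy]-2-methylbut-1-en-1-yl}dimethylalane (not isolated) | C[Al](C)/C=C(\C)CCO[Si](c1ccccc1)(c1ccccc1)C(C)(C)C | intermediate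
3 | (E)-6-[(tert-butyldiphenylsilyl)oxy]-4-methylhex-3-en-2-one | CC(=O)/C=C(\C)CCO[Si](c1ccccc1)(c1ccccc1)C(C)(C)C | intermediate
4 | (S,E)-6-[(tert-butyldiphenylsilyl)oxy]-4-methylhex-3-en-2-ol | C[C@H](O)/C=C(\C)CCO[Si](c1ccccc1)(c1ccccc1)C(C)(C)C | intermediate
5 | mixed ketene acetal of 4, (S,E)-5-[(1-methoxyethenyl)oxy]-3-methylhex-3-enyl silyl ether (not isolated) | C=C(OC)O[C@@H](C)/C=C(\C)CCO[Si](c1ccccc1)(c1ccccc1)C(C)(C)C | intermediate
6 | methyl (S,E)-3-{2-[(tert-butyldiphenylsilyl)oxy]ethyl}-3-methylhex-4-enoate | COC(=O)C[C@](C)(CCO[Si](c1ccccc1)(c1ccccc1)C(C)(C)C)/C=C/C | intermediate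
7 | methyl (S)-5-[(tert-butyldiphenylsilyl)oxy]-3-formyl-3-methylpentanoate (not isolated) | COC(=O)C[C@](C)(CCO[Si](c1ccccc1)(c1ccccc1)C(C)(C)C)C=O | intermediate
8 | methyl (S)-5-[(tert-butyldiphenylsilyl)oxy]-3-(dimethoxymethyl)-3-methylpentanoate | COC(=O)C[C@](C)(CCO[Si](c1ccccc1)(c1ccccc1)C(C)(C)C)C(OC)OC | intermediate
9 | methyl (3S)-5-[(tert-butyldiphenylsilyl)oxy]-3-(dimethoxymethyl)-3-methyl-2-(trifluoroacetyl)pentanoate, C2 epimers (not isolated) | COC(=O)C(C(=O)C(F)(F)F)[C@](C)(CCO[Si](c1ccccc1)(c1ccccc1)C(C)(C)C)C(OC)OC | intermediate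
10 | methyl (S)-5-[(tert-butyldiphenylsilyl)oxy]-2-diazo-3-(dimethoxymethyl)-3-methylpentanoate | COC(=O)C(=[N+]=[N-])[C@](C)(CCO[Si](c1ccccc1)(c1ccccc1)C(C)(C)C)C(OC)OC | intermediate
11 | methyl (S)-2-diazo-3-(dimethoxymethyl)-5-hydroxy-3-methylpentanoate | COC(=O)C(=[N+]=[N-])[C@](C)(CCO)C(OC)OC | intermediate
12 | methyl (S)-2-diazo-3-(dimethoxymethyl)-3-methyl-5-oxopentanoate | COC(=O)C(=[N+]=[N-])[C@](C)(CC=O)C(OC)OC | intermediate
13 | propadiene (allene) | C=C=C | starting material
14 | five-membered carbonyl ylide, aldehyde oxygen bound to the former carbenoid carbon C10 (not isolated) | COC(=O)[C-]1[O+]=CC[C@]1(C)C(OC)OC | intermediate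
15 | methyl (1R,2S,4S)-2-(dimethoxymethyl)-2-methyl-6-methylidene-7-oxabicyclo[2.2.1]heptane-1-carboxylate (acetal exo, methyl endo) | C=C1C[C@H]2C[C@](C)(C(OC)OC)[C@]1(C(=O)OC)O2 | intermediate
16 | methyl (1S,2S,4S)-2-(dimethoxymethyl)-4-hydroxy-2-methyl-6-methylidenecyclohexane-1-carboxylate | C=C1C[C@H](O)C[C@](C)(C(OC)OC)[C@H]1C(=O)OC | intermediate
17 | (1S,2S,4S)-2-(dimethoxymethyl)-4-hydroxy-2-methyl-6-methylidenecyclohexane-1-carbaldehyde | C=C1C[C@H](O)C[C@](C)(C(OC)OC)[C@H]1C=O | intermediate
18 | 2-bromoprop-2-en-1-ol | C=C(Br)CO | starting material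
19 | ethynyltrimethylsilane | C#C[Si](C)(C)C | starting material
20 | 2-methylidene-4-(trimethylsilyl)but-3-yn-1-ol | C=C(CO)C#C[Si](C)(C)C | intermediate
21 | 2-methylidene-4-(trimethylsilyl)but-3-ynal | C=C(C=O)C#C[Si](C)(C)C | intermediate
22 | 4-hydroxy-3-methylfuran-2(5H)-one (3-methyltetronic acid) | CC1=C(O)COC1=O | starting material
23 | 4-bromo-3-methylfuran-2(5H)-one | CC1=C(Br)COC1=O | intermediate
24 | [(4-bromo-3-methylfuran-2-yl)oxy](tert-butyl)dimethylsilane | Cc1c(Br)coc1O[Si](C)(C)C(C)(C)C | intermediate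
25 | (R)-4-bromo-5-[(R)-1-hydroxy-2-methylidene-4-(trimethylsilyl)but-3-yn-1-yl]-3-methylfuran-2(5H)-one | C[Si](C)(C)C#CC(=C)[C@@H](O)[C@H]1OC(=O)C(C)=C1Br | intermediate
26 | (R)-4-bromo-5-[(R)-1-(tert-butyldimethylsilyloxy)-2-methylidene-4-(trimethylsilyl)but-3-yn-1-yl]-3-methylfuran-2(5H)-one | C[Si](C)(C)C#CC(=C)[C@@H](O[Si](C)(C)C(C)(C)C)[C@H]1OC(=O)C(C)=C1Br | intermediate
27 | (9R)-carbinol: 3-methylfuran-2(5H)-one carrying at C4 the (R)-hydroxy[(1S,2S,4S)-2-(dimethoxymethyl)-4-hydroxy-2-methyl-6-methylidenecyclohexyl]methyl group and at C5 (S) the (R)-1-(tert-butyldimethylsilyloxy)-2-methylidene-4-(trimethylsilyl)but-3-ynyl group | C=C1C[C@H](O)C[C@](C)(C(OC)OC)[C@H]1[C@@H](O)C2=C(C)C(=O)O[C@@H]2[C@H](O[Si](C)(C)C(C)(C)C)C(=C)C#C[Si](C)(C)C | intermediate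
28 | 8,17-epoxide of 27, epoxide oxygen cis to H-7 and anti to the C6 side chain, (9R)-carbinol | C=C1C[C@H](O)C[C@](C)(C(OC)OC)[C@H]1[C@@H](O)[C@@]23O[C@@]3(C)C(=O)O[C@@H]2[C@H](O[Si](C)(C)C(C)(C)C)C(=C)C#C[Si](C)(C)C | intermediate
29 | 13-acetate of 28 | C=C1C[C@H](OC(C)=O)C[C@](C)(C(OC)OC)[C@H]1[C@@H](O)[C@@]23O[C@@]3(C)C(=O)O[C@@H]2[C@H](O[Si](C)(C)C(C)(C)C)C(=C)C#C[Si](C)(C)C | intermediate
30 | 9-ketone of 29 (α,β-epoxy ketone) | C=C1C[C@H](OC(C)=O)C[C@](C)(C(OC)OC)[C@H]1C(=O)[C@@]23O[C@@]3(C)C(=O)O[C@@H]2[C@H](O[Si](C)(C)C(C)(C)C)C(=C)C#C[Si](C)(C)C | intermediate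
31 | (9S)-carbinol, C9 epimer of 29 | C=C1C[C@H](OC(C)=O)C[C@](C)(C(OC)OC)[C@H]1[C@H](O)[C@@]23O[C@@]3(C)C(=O)O[C@@H]2[C@H](O[Si](C)(C)C(C)(C)C)C(=C)C#C[Si](C)(C)C | intermediate
32 | 9,13-diacetate of the 8,17-epoxy lactone | C=C1C[C@H](OC(C)=O)C[C@](C)(C(OC)OC)[C@H]1[C@H](OC(C)=O)[C@@]23O[C@@]3(C)C(=O)O[C@@H]2[C@H](O[Si](C)(C)C(C)(C)C)C(=C)C#C[Si](C)(C)C | intermediate
33 | 17-epimer of 34, methyl cis to the C9 side chain (not isolated) | C=C1C[C@H](OC(C)=O)C[C@](C)(C(OC)OC)[C@H]1[C@H](OC(C)=O)[C@]2(O)[C@H](C)C(=O)O[C@@H]2[C@H](O[Si](C)(C)C(C)(C)C)C(=C)C#C[Si](C)(C)C | intermediate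
34 | 8-hydroxy-17-methyl γ-lactone, methyl cis to 8-OH; 9,13-diacetate, 6-silyl ether, C2 dimethyl acetal, silyl enyne | C=C1C[C@H](OC(C)=O)C[C@](C)(C(OC)OC)[C@H]1[C@H](OC(C)=O)[C@]2(O)[C@@H](C)C(=O)O[C@@H]2[C@H](O[Si](C)(C)C(C)(C)C)C(=C)C#C[Si](C)(C)C | intermediate
35 | 1-iodoalkyne from 34 | C=C1C[C@H](OC(C)=O)C[C@](C)(C(OC)OC)[C@H]1[C@H](OC(C)=O)[C@]2(O)[C@@H](C)C(=O)O[C@@H]2[C@H](O[Si](C)(C)C(C)(C)C)C(=C)C#CI | intermediate
36 | (Z)-1-iodo-1,3-diene (C3=C4 Z, C5=C16) | C=C1C[C@H](OC(C)=O)C[C@](C)(C(OC)OC)[C@H]1[C@H](OC(C)=O)[C@]2(O)[C@@H](C)C(=O)O[C@@H]2[C@H](O[Si](C)(C)C(C)(C)C)C(=C)/C=C\I | intermediate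
37 | C2 aldehyde with (Z)-iododiene (seco compound for ring closure) | C=C1C[C@H](OC(C)=O)C[C@](C)(C=O)[C@H]1[C@H](OC(C)=O)[C@]2(O)[C@@H](C)C(=O)O[C@@H]2[C@H](O[Si](C)(C)C(C)(C)C)C(=C)/C=C\I | intermediate
38 | ten-membered ring (2S)-alcohol: 9,13-diacetate, 8-OH, (6R)-silyl ether | C=C1C[C@H](OC(C)=O)C[C@]2(C)[C@@H](O)/C=C\C(=C)[C@@H](O[Si](C)(C)C(C)(C)C)[C@H]3OC(=O)[C@H](C)[C@@]3(O)[C@@H](OC(C)=O)[C@@H]12 | intermediate
39 | 2,9,13-triacetate (6R)-silyl ether | C=C1C[C@H](OC(C)=O)C[C@]2(C)[C@@H](OC(C)=O)/C=C\C(=C)[C@@H](O[Si](C)(C)C(C)(C)C)[C@H]3OC(=O)[C@H](C)[C@@]3(O)[C@@H](OC(C)=O)[C@@H]12 | intermediate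
40 | 2,9,13-triacetate (6R)-alcohol (6-epi-hydroxy analogue of the target) | C=C1C[C@H](OC(C)=O)C[C@]2(C)[C@@H](OC(C)=O)/C=C\C(=C)[C@@H](O)[C@H]3OC(=O)[C@H](C)[C@@]3(O)[C@@H](OC(C)=O)[C@@H]12 | intermediate
41 | CNP0268873.2 | C=C1C[C@H](OC(C)=O)C[C@]2(C)[C@@H](OC(C)=O)/C=C\C(=C)[C@H](Cl)[C@H]3OC(=O)[C@H](C)[C@@]3(O)[C@@H](OC(C)=O)[C@@H]12 | target

**Step count and risks**
Total steps: 30. Longest linear sequence: 24 steps (steps 1–10 and 17–30); steps 11–16 make the bromobutenolide 26.

Steps most likely to fail: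

Step 8 (Proposed new method). The ylide may be intercepted too slowly by allene (carbenoid dimerisation, proton shift of the ylide), or allene may add with the wrong regiochemistry or from the wrong face. The fallback builds ring A by two known C–C bond formations and sets out from 8. Buffered fluoride desilylation gives the hydroxy ester F1 and Dess–Martin oxidation gives the aldehyde F2. CrCl2-mediated asymmetric 2-bromoallylation with 2,3-dibromopropene and a chiral sulfonamide–oxazoline ligand forms C12–C13 and the C13 carbinol in the bromo alcohol F3, which is silylated (TBSCl, imidazole) to the silyl ether F4. Palladium-catalysed intramolecular α-alkenylation of the ester enolate (Pd2(dba)3, 2-dicyclohexylphosphino-2′,4′,6′-triisopropylbiphenyl, LiN(SiMe3)2, toluene) forms C10–C11 and gives the ring A ester F5. Bu4NF removes the silyl group and the route is rejoined at 16.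

Step 9. The samarium dienolate may be protonated on the wrong face at C10, or at C20 with conjugation of the alkene. The fallback fixes C10 in a ring closure instead of a protonation, again from 8 through the hydroxy ester F1 and the aldehyde F2. Asymmetric propargylation (allenylboronic acid pinacol ester, chiral phosphoric acid) gives the homopropargylic alcohol F6, silylation gives the silyl ether F7, and iodination of the ester enolate (LiN(i-Pr)2; I2) gives the α-iodo ester F8. Bu3SnH/AIBN-mediated 6-exo-dig cyclisation of the C10 radical onto the alkyne, through a chair-like transition state with ester and silyloxy group equatorial, should give the ring A ester F5, and desilylation returns to 16.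

Step 27. Ring closure may be slow against transannular strain, so that the C–I bond is reduced or dimers form, and facial selectivity at C2 may be poor. The fallback moves the ring closure to C3=C4 by olefin metathesis and sets out from 34. Bu4NF/AcOH removes the alkynyl silane to give the terminal enyne F9; semihydrogenation (H2, Pd/CaCO3 poisoned with Pb(OAc)2, quinoline) gives the terminal diene F10; PPTS hydrolysis gives the aldehyde F11. CrCl2/NiCl2-mediated addition of vinyl bromide with a chiral sulfonamide ligand gives the C2 vinyl carbinol F12. Ring-closing metathesis with the second-generation Grubbs catalyst at high dilution, relying on the preference of a ten-membered ring for the cis olefin, returns to 38.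

Further compounds
F1 | step 8 | methyl (S)-3-(dimethoxymethyl)-5-hydroxy-3-methylpentanoate | COC(=O)C[C@](C)(CCO)C(OC)OC
F2 | step 8 | methyl (S)-3-(dimethoxymethyl)-3-methyl-5-oxopentanoate | COC(=O)C[C@](C)(CC=O)C(OC)OC
F3 | step 8 | methyl (3S,5R)-7-bromo-3-(dimethoxymethyl)-5-hydroxy-3-methyloct-7-enoate | COC(=O)C[C@](C)(C[C@@H](O)CC(Br)=C)C(OC)OC
F4 | step 8 | tert-butyldimethylsilyl ether of F3 | COC(=O)C[C@](C)(C[C@@H](O[Si](C)(C)C(C)(C)C)CC(Br)=C)C(OC)OC
F5 | step 8 | methyl (1S,2S,4S)-4-(tert-butyldimethylsilyloxy)-2-(dimethoxymethyl)-2-methyl-6-methylidenecyclohexane-1-carboxylate | C=C1C[C@H](O[Si](C)(C)C(C)(C)C)C[C@](C)(C(OC)OC)[C@H]1C(=O)OC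
F6 | step 9 | methyl (3S,5S)-3-(dimethoxymethyl)-5-hydroxy-3-methyloct-7-ynoate | COC(=O)C[C@](C)(C[C@@H](O)CC#C)C(OC)OC
F7 | step 9 | tert-butyldimethylsilyl ether of F6 | COC(=O)C[C@](C)(C[C@@H](O[Si](C)(C)C(C)(C)C)CC#C)C(OC)OC
F8 | step 9 | 2-iodo derivative of F7 (C2 epimers) | COC(=O)C(I)[C@](C)(C[C@@H](O[Si](C)(C)C(C)(C)C)CC#C)C(OC)OC
F9 | step 27 | terminal enyne from 34 | C=C1C[C@H](OC(C)=O)C[C@](C)(C(OC)OC)[C@H]1[C@H](OC(C)=O)[C@]2(O)[C@@H](C)C(=O)O[C@@H]2[C@H](O[Si](C)(C)C(C)(C)C)C(=C)C#C
F10 | step 27 | terminal 1,3-diene from F9 | C=C1C[C@H](OC(C)=O)C[C@](C)(C(OC)OC)[C@H]1[C@H](OC(C)=O)[C@]2(O)[C@@H](C)C(=O)O[C@@H]2[C@H](O[Si](C)(C)C(C)(C)C)C(=C)C=C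
F11 | step 27 | C2 aldehyde from F10 | C=C1C[C@H](OC(C)=O)C[C@](C)(C=O)[C@H]1[C@H](OC(C)=O)[C@]2(O)[C@@H](C)C(=O)O[C@@H]2[C@H](O[Si](C)(C)C(C)(C)C)C(=C)C=C
F12 | step 27 | (2S)-vinyl carbinol from F11 | C=C1C[C@H](OC(C)=O)C[C@](C)([C@@H](O)C=C)[C@H]1[C@H](OC(C)=O)[C@]2(O)[C@@H](C)C(=O)O[C@@H]2[C@H](O[Si](C)(C)C(C)(C)C)C(=C)C=C
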